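**Structural features**

The target is a daucane sesquiterpenoid diester. A cyclopentane (C1–C5) is trans-fused through the C1–C5 bond to a cycloheptene (C1, C5, C6, C7, C8, C9, C10). The numbering used here is: C1 the methyl-bearing quaternary fusion carbon, C2 and C3 methylenes, C4 the isopropyl carbinol, C5 the fusion CH, C6 the aroyloxy carbon, C7=C8 the alkene with its methyl on C8, C9 the acetoxy carbon, C10 a methylene. Four stereocentres are contiguous (C4, C5 and C6 in a row, with the quaternary C1 on the other side of C5), and the fifth, C9, is separated from them by the alkene and by C10. The configuration is 1R,4R,5S,6S,9S, with the C1 methyl and the C4 hydroxyl on one face and H5, O6 and O9 on the other. The fragile parts are the two allylic esters on either side of the trisubstituted alkene (ionisation, acyl migration across the cis-ene-1,4-diol), the tertiary carbinol (dehydration) and the free phenol. The real difficulty lies in the all-carbon quaternary centre C1 next to C5 with a trans fusion, in the crowded tertiary carbinol C4, and in telling O6 and O9 apart. The key step exploits the sequence C4–C5–C1 of the five-membered ring together with the exocyclic C5–C6 bond: with C4 as a ketone, C1 is the β carbon and C5 the α carbon of a cyclopentenone, so methyl can be delivered to C1 and the enolate formed can bring in C6 through C5, the Z alkene C7=C8 arriving as a Z iodoalkene that later closes C8–C9.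

**Logic of the disconnections**

Phenol and C6 ester. The O–Si bond on the phenol of 22 and then the acyl C–O bond at O6 are cut, which leads from 23 through 22 to 19 and 20. The aroyl group is the only aromatic fragment and the part most exposed to nucleophiles, so it goes on last. The cut leaves a C15 core. The forward steps must acylate a hindered secondary allylic hydroxyl without touching the tertiary C4 hydroxyl or moving the C9 acetate, and the final desilylation must spare two esters.

C9 acetate and C6 silyl ether. The acetyl C–O bond at O9 and the Si–O bond at O6 connect 19, 18 and 17. The two allylic hydroxyls appear at different times (O6 in the aldol, O9 in the ring closure), so a silyl group put on O6 early marks it and no selective reaction on a diol is needed. The forward demand is an acetylation that ignores the tertiary hydroxyl and a desilylation under non-basic conditions.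

C8–C9. 17 is opened at the C8–C9 bond to 15. This bond joins an sp2 carbon that can be made nucleophilic from its iodide to a carbinol carbon that can be an aldehyde, and cutting it turns the bicycle into a monocycle. The forward step must close a seven-membered ring, tolerate a free tertiary hydroxyl, and set C9.

C9 aldehyde. 15 is traced to 13 by restoring one carbon as a terminal alkene on C9. An allyl group is a robust carrier of the C10–C9 unit through organometallic steps. The forward cleavage must prefer the monosubstituted alkene to the iodoalkene.

C4–isopropyl bond. 13 goes back through 12 to 11 by cutting the bond between C4 and the isopropyl carbon and removing the O6 silyl group. This returns the C4 ketone that the enolate chemistry needs. The forward addition must deliver a branched nucleophile to a hindered, enolisable ketone on the face anti to the C5 substituent, without β-elimination of O6, which is why O6 is silylated first.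

C1–CH3 and C5–C6. 11 is cut at these two bonds to 4, 9 and 8. Both bonds flank the fusion bond, and cutting them removes three stereocentres at once and leaves an achiral enone and an achiral aldehyde. The forward step must control the face at C1 by a catalyst, the face at C5 by the C1 substituents, and the C5/C6 relation by the enolate geometry.

C1–C10. 4 is cut at the bond between the ring and the allyl group to 1 and 2. The forward step is an addition to a vinylogous ester with carbonyl transposition, which must not move the skipped alkene into conjugation.

C8–I. 8 is traced through 7 to 5 by removing iodine and hydrogen from the alkene and adjusting the oxidation level. The forward hydrometalation must be trans and place iodine on the methyl-bearing carbon.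

**Other disconnections considered**

Alternative 1: The cut takes C8 out from between C7 and C9, contracting the seven-membered ring to the cyclohexene of the trans-hydrindene A1 with a C7=C9 double bond. In the forward direction dibromocarbene adds to that alkene to give the gem-dibromocyclopropane A2. AgOAc in acetic acid then removes the endo bromide while the C7–C9 bond opens in a disrotatory way to a 2-bromocycloheptenyl cation, which acetate captures at C9 to give the bromo acetate A3.
- In favour: six-membered-ring chemistry for the trans fusion, and one operation that creates the ring size, the alkene position and the C9–O bond.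
- Better than the chosen plan on one point: the acetate of the target comes from the key step itself, and O4 and O6 already carry different silyl groups, whereas the chosen plan needs a silylation–desilylation pair to distinguish O6 from O9.
- Against: A1 still contains the quaternary C1, the C4 carbinol and the C5/C6 pair, so the key step solves none of the hard stereochemical problems and A1 needs a long synthesis of its own.
- Against: the allyl cation can be captured at C7 as well as at C9, and the face of capture at C9 is decided only by the ring.
- Against: hot acetic acid with a silver salt threatens the tertiary silyl ether.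
- Against: the bromine on C8 of A3 must afterwards be exchanged for methyl, on a substrate whose allylic acetate is itself reactive toward zerovalent palladium and toward cuprates.
- Comparison: the ring expansion is a cationic electrocyclic opening with two regiochemical outcomes; the chosen cascade is a closed-transition-state enolate reaction whose weak point is one facial preference. The chosen key step builds two skeletal bonds and three stereocentres, the alternative one C–O bond and one stereocentre. After the key step the alternative is equal or slightly shorter (methylation, desilylation, aroylation, phenol release); before it, it is much longer.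

Alternative 2: The cut is the ring bond C4–C5, which opens the cyclopentane to the acyclic diazo ester A5. Its carbene carbon is C5 (C6 being the ester carbon), attached to the quaternary C1, and its C4 is a silyl-protected secondary carbinol carrying the isopropyl group, derived from L-valine A4. In the forward direction Rh2(OAc)4 forms the rhodium carbene, which inserts into the C4–H bond five atoms away with retention and gives cyclopentane A6.
- Better than the chosen plan at C4: the configuration comes from the chiral pool and the retention of the insertion, not from the face selectivity of an organometallic addition to a hindered ketone.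
- In favour: the ether oxygen activates the C–H bond, five-membered closure is the preferred mode, and the C5 ester centre can be equilibrated to the arrangement the target needs (trans to isopropyl and to the C10 arm).
- Against: A5 needs an acyclic quaternary stereocentre C1 that nothing in this plan creates selectively.
- Against: the carbene sits next to an acetal, so oxonium ylide formation with a methoxy oxygen and insertion into O–CH3 or into the isopropyl methine compete with the hindered tertiary C–H bond.
- Against: C7, C8, the C6 configuration and the whole seven-membered ring remain to be built from the ester of A6.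
- Comparison: the insertion is a concerted three-centre process that must choose among several C–H bonds and heteroatoms, whereas in the chosen cascade the enolate regiochemistry is fixed by the conjugate addition. The alternative's key step forms one skeletal bond and closes one ring, the chosen one forms two bonds and three stereocentres without closing a ring. On step count the chosen plan is clearly shorter; the two are equal only in the final ester chemistry.

Alternative 3: The cut is C6–C7, the other end of the alkene. The precursor A7 is a cyclopentane with an aldehyde (C6) on C5 and, on C1, the chain CH2–CH(OAc)–C(CH3)=CHI with Z geometry. In the forward direction CrCl2 with catalytic NiCl2 turns the iodide into an alkenylchromium species at C7, which adds to the C6 aldehyde and closes the ring to A8.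
- Equal to the chosen plan: the ring-closing reaction type and the reliability of the organochromium step are the same.
- Better than the chosen plan at C9: C9 and its acetate are set in an open chain under reagent control before the ring exists, whereas the chosen plan lets the ring closure decide C9.
- Better by two steps in the endgame: the hydroxyl that the closure creates is the one to be aroylated, so no silyl group has to go on and off O6.
- Against: the aldehyde sits on C5 between the quaternary C1 and the fully substituted C4, so it is hindered and epimerisable.
- Against: C6 becomes the centre decided by the ring closure, next to that congested carbon.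
- Against: the allylic acetate must survive zerovalent nickel and divalent chromium, which can turn allylic esters into allylmetal species.
- Against: C5–C6 is no longer made by an aldol, so the trans arrangement of the C1 and C5 arms and the Z-configured iodoalkene beside an acetoxy stereocentre each need a separate stereocontrolled construction.
- Comparison: the chosen plan places the closed-transition-state aldol at C6 and leaves C9 to the ring closure; the alternative does the reverse. Overall length is expected to be similar or longer for the alternative because A7 is harder to reach than 15.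

Key step: step 4

Remark on the chemistry: 4-(tert-butyldimethylsilyloxy)benzoic acid 20 is taken as a catalogue reagent. The chiral carbene ligand L* (a 4,5-diphenylimidazolin-2-ylidene with one N-(2,6-diethylphenyl) and one N-(2-sulfonatophenyl) group, used as its silver complex Ag(L*)) is a catalyst component and is not counted among the steps.

Remark on the stereochemical labels: C1, C5, C6 and the Z iodoalkene of 11 map onto the target without change. The CIP label of C6 is R while iodine (or chromium) is on C8 (compounds 11–16) and becomes S from 17 on, although no bond at C6 is touched.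

**Steps**

Step 1
Reactants: 1 3-ethoxycyclopent-2-en-1-one; 2 allylmagnesium bromide
Product: 4 3-allylcyclopent-2-en-1-one, via bromomagnesium 1-allyl-3-ethoxycyclopent-2-en-1-olate 3 (not isolated)
Conditions: 2 (1.2 equiv), THF, −78 to 0 °C; then 1 M aq HCl, 0 °C, 15 min
Reagents that add atoms: water, O
Why: Stork–Danheiser alkylative carbonyl transposition: 1,2-addition of the Grignard reagent to the vinylogous ester, then acid hydrolysis of the enol ether with loss of the tertiary hydroxyl gives the 3-substituted enone; brief cold acid should keep the skipped alkene out of conjugation.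

Step 2
Reactants: 5 but-2-yn-1-ol
Product: 7 (Z)-3-iodobut-2-en-1-ol, via cyclic sodium alkenylalanate 6 (not isolated)
Conditions: NaAlH2(OCH2CH2OMe)2 (1.5 equiv), THF, 0 °C to rt; then I2, THF, −78 to 0 °C; aq Na2S2O3
Reagents that add atoms: iodine, [I][I]
Why: Hydroxyl-directed trans-hydroalumination of a propargylic alcohol followed by iodinolysis with retention; the five-membered O–Al–C chelate places aluminium, and then iodine, on the methyl-bearing carbon cis to the CH2O group, which fixes the Z geometry.

Step 3
Reactants: 7 (Z)-3-iodobut-2-en-1-ol
Product: 8 (Z)-3-iodobut-2-enal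
Conditions: activated MnO2 (15 equiv), CH2Cl2, rt, dark; filtered and used at once
Reagents that add atoms: none
Why: Allylic alcohol oxidation on the MnO2 surface under neutral heterogeneous conditions, chosen to avoid Z to E isomerisation of the light- and acid-sensitive β-iodo enal.

Step 4
Reactants: 4 3-allylcyclopent-2-en-1-one; 9 trimethylaluminium; 8 (Z)-3-iodobut-2-enal
Product: 11 (2S,3R)-2-[(1R,2Z)-1-hydroxy-3-iodobut-2-en-1-yl]-3-methyl-3-(prop-2-en-1-yl)cyclopentan-1-one, via dimethylaluminium (R)-3-allyl-3-methylcyclopent-1-en-1-olate 10 (not isolated)
Conditions: Cu(OTf)2 (5 mol%), Ag(L*) (5 mol%), 9 (1.2 equiv), THF, −78 °C; then 8 (1.5 equiv), −78 to −40 °C; aq potassium sodium tartrate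
Reagents that add atoms: none
Why: Copper-catalysed asymmetric conjugate addition of a trialkylaluminium to a β-substituted cyclopentenone with aldol trapping of the aluminium enolate, a known reaction class. Cu(OTf)2 is reduced by 9 to a monovalent copper carbene complex; methyl passes from aluminium to copper and then to C1 of 4 (π-complex, trivalent copper intermediate, reductive elimination), and the ligand enantiomer is chosen so that methyl enters the face that makes C1 R. The dimethylaluminium enolate 10 is regiodefined (C4–O, C5) and, being the enolate of a cyclic ketone, necessarily E; it adds to 8 through a closed six-membered chair transition state with the iodobutenyl group equatorial, which gives the anti relation of C5 and C6. The aldehyde approaches the enolate face anti to allyl, the larger of the two C1 substituents, so the new C5–C6 bond is trans to C10 and cis to the C1 methyl (C5 S); this is the selectivity the step needs most and it rests only on the size difference between allyl and methyl. No ring is closed. The step also needs 1,2-addition to the enal and no methyl transfer from leftover 9 to 8, which the near-stoichiometric charge of 9 and the low temperature should secure. The Z iodoalkene is a spectator and is kept cold and dark to hold its geometry.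

Step 5
Reactants: 11 (2S,3R)-2-[(1R,2Z)-1-hydroxy-3-iodobut-2-en-1-yl]-3-methyl-3-(prop-2-en-1-yl)cyclopentan-1-one
Product: 12 (2S,3R)-2-[(1R,2Z)-3-iodo-1-(triethylsilyloxy)but-2-en-1-yl]-3-methyl-3-(prop-2-en-1-yl)cyclopentan-1-one
Conditions: TESOTf (1.2 equiv), 2,6-lutidine (2 equiv), CH2Cl2, −78 °C
Reagents that add atoms: triethylsilyl trifluoromethanesulfonate, CC[Si](CC)(CC)OS(=O)(=O)C(F)(F)F
Why: O-silylation of a hindered β-hydroxy ketone with a silyl triflate and a non-nucleophilic base at low temperature, which should avoid retro-aldol and β-elimination; no stereocentre is touched.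

Step 6
Reactants: 12 (2S,3R)-2-[(1R,2Z)-3-iodo-1-(triethylsilyloxy)but-2-en-1-yl]-3-methyl-3-(prop-2-en-1-yl)cyclopentan-1-one
Product: 13 (1R,2S,3R)-2-[(1R,2Z)-3-iodo-1-(triethylsilyloxy)but-2-en-1-yl]-3-methyl-1-(propan-2-yl)-3-(prop-2-en-1-yl)cyclopentan-1-ol
Conditions: CeCl3 (3.5 equiv, dried), i-PrMgCl (3 equiv), THF, −78 °C, 1 h; then 12, −78 °C; aq NH4Cl at −78 °C
Reagents that add atoms: isopropylmagnesium chloride, CC(C)[Mg]Cl
Why: Organocerium addition to a hindered, enolisable ketone; the weakly basic cerium reagent should suppress enolisation, β-hydride reduction and iodine–magnesium exchange at −78 °C. The nucleophile should enter the carbonyl face anti to the large C5 substituent (the face of H5), which puts the hydroxyl cis to the C5–C6 bond and makes C4 R.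

Step 7
Reactants: 13 (1R,2S,3R)-2-[(1R,2Z)-3-iodo-1-(triethylsilyloxy)but-2-en-1-yl]-3-methyl-1-(propan-2-yl)-3-(prop-2-en-1-yl)cyclopentan-1-ol
Product: 15 2-{(1R,2S,3R)-3-hydroxy-2-[(1R,2Z)-3-iodo-1-(triethylsilyloxy)but-2-en-1-yl]-1-methyl-3-(propan-2-yl)cyclopentyl}acetaldehyde, via vicinal diol 14 (not isolated)
Conditions: OsO4 (2 mol%), NaIO4 (4 equiv), 2,6-lutidine (2 equiv), dioxane/H2O 3:1, rt
Reagents that add atoms: osmium tetroxide, O=[Os](=O)(=O)=O (catalytic oxygen carrier); sodium periodate, [Na+].[O-][I](=O)(=O)=O (stoichiometric oxygen source)
Why: Lemieux–Johnson oxidative cleavage; the monosubstituted terminal alkene should be dihydroxylated well before the hindered, iodine-deactivated trisubstituted alkene, and the buffer protects the silyl ether. The C4 hydroxyl and the new aldehyde arm are trans on the ring and cannot form a lactol.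

Step 8
Reactants: 15 2-{(1R,2S,3R)-3-hydroxy-2-[(1R,2Z)-3-iodo-1-(triethylsilyloxy)but-2-en-1-yl]-1-methyl-3-(propan-2-yl)cyclopentyl}acetaldehyde
Product: 17 (1R,4R,5S,6S,9S)-6-(triethylsilyloxy)dauc-7-ene-4,9-diol, via alkenylchromium dichloride 16 (not isolated)
Conditions: CrCl2 (8 equiv), NiCl2 (2 mol% of the CrCl2), degassed DMSO, 0.005 M, rt
Reagents that add atoms: none
Why: Intramolecular Nozaki–Hiyama–Kishi reaction: zerovalent nickel inserts into the C8–I bond, transmetalation gives the trivalent alkenylchromium species 16, and this adds to the C9 aldehyde in a 7-exo-trig closure that tolerates the free tertiary hydroxyl. The Z geometry is retained, and C9 should form S if the chromium-bound aldehyde oxygen turns away from the C1 methyl, a substrate-controlled preference that is expected but not assured.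

Step 9
Reactants: 17 (1R,4R,5S,6S,9S)-6-(triethylsilyloxy)dauc-7-ene-4,9-diol
Product: 18 (1R,4R,5S,6S,9S)-9-acetoxy-6-(triethylsilyloxy)dauc-7-en-4-ol
Conditions: Ac2O (1.5 equiv), pyridine, DMAP (0.1 equiv), CH2Cl2, 0 °C
Reagents that add atoms: acetic anhydride, CC(=O)OC(C)=O
Why: DMAP-catalysed acetylation of the secondary allylic hydroxyl; the tertiary C4 hydroxyl, flanked by isopropyl and the ring fusion, should not react at 0 °C.

Step 10
Reactants: 18 (1R,4R,5S,6S,9S)-9-acetoxy-6-(triethylsilyloxy)dauc-7-en-4-ol
Product: 19 (1R,4R,5S,6S,9S)-9-acetoxydauc-7-ene-4,6-diol
Conditions: HF·pyridine, pyridine, THF, 0 °C to rt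
Reagents that add atoms: none
Why: Fluoride-mediated cleavage of a secondary triethylsilyl ether under buffered, non-basic conditions, chosen so that no alkoxide forms that could move the acetyl group from O9 to O6 and no strong acid ionises the allylic esters.

Step 11
Reactants: 19 (1R,4R,5S,6S,9S)-9-acetoxydauc-7-ene-4,6-diol; 20 4-(tert-butyldimethylsilyloxy)benzoic acid
Product: 22 (1R,4R,5S,6S,9S)-9-acetoxy-6-[4-(tert-butyldimethylsilyloxy)benzoyloxy]dauc-7-en-4-ol, via O-acylisourea 21 (not isolated)
Conditions: 20 (2 equiv), 1-ethyl-3-(3-dimethylaminopropyl)carbodiimide hydrochloride (EDC·HCl, 2.5 equiv), DMAP (2.5 equiv), CH2Cl2, rt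
Reagents that add atoms: none
Why: Steglich esterification through the O-acylisourea and the acylpyridinium ion; only the secondary C6 hydroxyl is accessible, the tertiary C4 hydroxyl is not acylated, and the configuration at C6 is retained because the C–O bond is not broken.

Step 12
Reactants: 22 (1R,4R,5S,6S,9S)-9-acetoxy-6-[4-(tert-butyldimethylsilyloxy)benzoyloxy]dauc-7-en-4-ol
Product: 23 (1R,4R,5S,6S,9S)-9-acetoxy-6-(4-hydroxybenzoyloxy)dauc-7-en-4-ol
Conditions: TBAF (1.2 equiv), AcOH (1.2 equiv), THF, 0 °C
Reagents that add atoms: none
Why: Aryl silyl ethers are cleaved by fluoride much faster than alkyl esters are attacked, and acetic acid buffering keeps the medium from becoming basic, so both esters and the allylic system should survive.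

**Compound list**

1 | 3-ethoxycyclopent-2-en-1-one | CCOC1=CC(=O)CC1 | starting material
2 | allylmagnesium bromide | C=CC[Mg]Br | starting material
3 | bromomagnesium 1-allyl-3-ethoxycyclopent-2-en-1-olate (racemic) | C=CCC1(O[Mg]Br)C=C(OCC)CC1 | intermediate (not isolated)
4 | 3-allylcyclopent-2-en-1-one | C=CCC1=CC(=O)CC1 | intermediate
5 | but-2-yn-1-ol | CC#CCO | starting material
6 | cyclic sodium alkenylalanate (five-membered O–Al–C ring, aluminium on the methyl-bearing alkene carbon, two 2-methoxyethoxy groups on aluminium) | [Na+].CC1=CCO[Al-]1(OCCOC)OCCOC | intermediate (not isolated)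
7 | (Z)-3-iodobut-2-en-1-ol | OC/C=C(/C)I | intermediate
8 | (Z)-3-iodobut-2-enal | O=C/C=C(/C)I | intermediate
9 | trimethylaluminium | C[Al](C)C | starting material
10 | dimethylaluminium (R)-3-allyl-3-methylcyclopent-1-en-1-olate | C=CC[C@@]1(C)CCC(O[Al](C)C)=C1 | intermediate (not isolated)
11 | (2S,3R)-2-[(1R,2Z)-1-hydroxy-3-iodobut-2-en-1-yl]-3-methyl-3-(prop-2-en-1-yl)cyclopentan-1-one | C=CC[C@@]1(C)CCC(=O)[C@@H]1[C@@H](O)/C=C(/C)I | intermediate
12 | (2S,3R)-2-[(1R,2Z)-3-iodo-1-(triethylsilyloxy)but-2-en-1-yl]-3-methyl-3-(prop-2-en-1-yl)cyclopentan-1-one | C=CC[C@@]1(C)CCC(=O)[C@@H]1[C@@H](O[Si](CC)(CC)CC)/C=C(/C)I | intermediate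
13 | (1R,2S,3R)-2-[(1R,2Z)-3-iodo-1-(triethylsilyloxy)but-2-en-1-yl]-3-methyl-1-(propan-2-yl)-3-(prop-2-en-1-yl)cyclopentan-1-ol | C=CC[C@@]1(C)CC[C@@](O)(C(C)C)[C@@H]1[C@@H](O[Si](CC)(CC)CC)/C=C(/C)I | intermediate
14 | vicinal diol from 13 (2,3-dihydroxypropyl in place of allyl; both epimers at the new carbinol) | OCC(O)C[C@@]1(C)CC[C@@](O)(C(C)C)[C@@H]1[C@@H](O[Si](CC)(CC)CC)/C=C(/C)I | intermediate (not isolated)
15 | 2-{(1R,2S,3R)-3-hydroxy-2-[(1R,2Z)-3-iodo-1-(triethylsilyloxy)but-2-en-1-yl]-1-methyl-3-(propan-2-yl)cyclopentyl}acetaldehyde | O=CC[C@@]1(C)CC[C@@](O)(C(C)C)[C@@H]1[C@@H](O[Si](CC)(CC)CC)/C=C(/C)I | intermediate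
16 | alkenylchromium dichloride from 15 (CrCl2 in place of iodine on C8, Z geometry kept) | O=CC[C@@]1(C)CC[C@@](O)(C(C)C)[C@@H]1[C@@H](O[Si](CC)(CC)CC)/C=C(/C)[Cr](Cl)Cl | intermediate (not isolated)
17 | (1R,4R,5S,6S,9S)-6-(triethylsilyloxy)dauc-7-ene-4,9-diol | O[C@H]1C[C@@]2(C)CC[C@@](O)(C(C)C)[C@@H]2[C@@H](O[Si](CC)(CC)CC)C=C1C | intermediate
18 | (1R,4R,5S,6S,9S)-9-acetoxy-6-(triethylsilyloxy)dauc-7-en-4-ol | CC(=O)O[C@H]1C[C@@]2(C)CC[C@@](O)(C(C)C)[C@@H]2[C@@H](O[Si](CC)(CC)CC)C=C1C | intermediate
19 | (1R,4R,5S,6S,9S)-9-acetoxydauc-7-ene-4,6-diol | CC(=O)O[C@H]1C[C@@]2(C)CC[C@@](O)(C(C)C)[C@@H]2[C@@H](O)C=C1C | intermediate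
20 | 4-(tert-butyldimethylsilyloxy)benzoic acid | CC(C)(C)[Si](C)(C)Oc1ccc(cc1)C(=O)O | starting material
21 | O-acylisourea from 20 and EDC | CCN=C(NCCCN(C)C)OC(=O)c1ccc(O[Si](C)(C)C(C)(C)C)cc1 | intermediate (not isolated)
22 | (1R,4R,5S,6S,9S)-9-acetoxy-6-[4-(tert-butyldimethylsilyloxy)benzoyloxy]dauc-7-en-4-ol | CC(=O)O[C@H]1C[C@@]2(C)CC[C@@](O)(C(C)C)[C@@H]2[C@@H](OC(=O)c2ccc(O[Si](C)(C)C(C)(C)C)cc2)C=C1C | intermediate
23 | (1R,4R,5S,6S,9S)-9-acetoxy-6-(4-hydroxybenzoyloxy)dauc-7-en-4-ol, i.e. (3R,3aS,4S,7S,8aR)-7-acetoxy-3-hydroxy-6,8a-dimethyl-3-(propan-2-yl)-1,2,3,3a,4,7,8,8a-octahydroazulen-4-yl 4-hydroxybenzoate | CC(=O)O[C@H]1C[C@@]2(C)CC[C@@](O)(C(C)C)[C@@H]2[C@@H](OC(=O)c2ccc(O)cc2)C=C1C | target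

**Step count and uncertain steps**

Total: 12 steps. Longest linear sequence: 11 steps (5 to 23 through steps 2–12); the enone branch (1 to 23) is 10 steps.

Step 4 (key step). The most likely failure is insufficient discrimination between the two faces of enolate 10, since only allyl against methyl at C1 decides C5. The second is consumption of 8 by methyl transfer from aluminium before the sluggish aluminium enolate has reacted. The third is erosion of enantioselectivity on the five-membered enone. Fallback: the conjugate addition and the aldol are separated. Starting from 4, the same copper-catalysed methylation is quenched with TMSOTf to give (R)-3-allyl-3-methyl-1-(trimethylsilyloxy)cyclopent-1-ene F1, which is isolated so that its enantiopurity can be checked before 8 is spent. MeLi in THF at 0 °C then releases lithium (R)-3-allyl-3-methylcyclopent-1-en-1-olate F2. This enolate is free of methylaluminium species and more nucleophilic, and it is combined with 8 at −78 °C (closed transition state, E enolate, anti aldol) to come back to the route at 11.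

Step 6. The most likely failure is reduction of the ketone by β-hydride transfer from the isopropyl reagent, or enolisation, both favoured by the crowding at C4. Iodine–magnesium exchange at the iodoalkene is the further risk if transmetalation to cerium is incomplete. Fallback: the order of events and the nucleophile are changed. Starting from 12, OsO4/NaIO4 cleaves the allyl group through the keto diol F3 to the keto aldehyde F4. CrCl2 with catalytic NiCl2 converts F4 through the alkenylchromium dichloride F5 into the bicyclic hydroxy ketone F6, the aldehyde reacting in preference to the ketone. Excess 2-propenylmagnesium bromide with CeCl3, a reagent that cannot reduce by hydride transfer and now meets no iodoalkene, adds to C4 to give the isopropenyl carbinol F7. RhCl(PPh3)3 under H2 saturates the 1,1-disubstituted alkene in preference to the trisubstituted ring alkene, and the route is rejoined at 17. The C4 facial selectivity on the bicyclic ketone would have to be confirmed.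

Step 8. The most likely failure is poor facial selectivity at C9, because only the conformation of the forming seven-membered ring decides it. Intermolecular coupling is the second risk if dilution is insufficient. Fallback: C9 is reset by reagent control. Starting from 15, the closure is run as described. The C9 epimer (1R,4R,5S,6S,9R)-6-(triethylsilyloxy)dauc-7-ene-4,9-diol F8, alone or mixed with 17, is oxidised with Dess–Martin periodinane to the enone (1R,4R,5S,6S)-4-hydroxy-6-(triethylsilyloxy)dauc-7-en-9-one F9. Corey–Bakshi–Shibata reduction with BH3·SMe2 and the (R)-configured 2-methyl oxazaborolidine, with the alkenyl side as the large group, returns the route to 17.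

Step 10. The most likely failure is migration of the acetyl group from O9 to the freshly freed O6 across the cis-ene-diol, or ionisation of the allylic acetate if the medium is too acidic. Fallback: the silyl group is removed before any acetate is present. Starting from 17, HF·pyridine gives (1R,4R,5S,6S,9S)-dauc-7-ene-4,6,9-triol F10. Its less hindered C9 hydroxyl (flanked by a methylene, whereas O6 sits next to the fusion CH between C1 and C4) is acetylated site-selectively with Ac2O (1.0 equiv) and 2,4,6-collidine in CH2Cl2 at −40 °C, which rejoins the route at 19.

**Further compounds**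

F1 | step 4 | (R)-3-allyl-3-methyl-1-(trimethylsilyloxy)cyclopent-1-ene | C=CC[C@@]1(C)CCC(O[Si](C)(C)C)=C1
F2 | step 4 | lithium (R)-3-allyl-3-methylcyclopent-1-en-1-olate | C=CC[C@@]1(C)CCC(O[Li])=C1
F3 | step 6 | keto diol from 12 (2,3-dihydroxypropyl in place of allyl; both epimers at the new carbinol) | OCC(O)C[C@@]1(C)CCC(=O)[C@@H]1[C@@H](O[Si](CC)(CC)CC)/C=C(/C)I
F4 | step 6 | 2-{(1R,2S)-2-[(1R,2Z)-3-iodo-1-(triethylsilyloxy)but-2-en-1-yl]-1-methyl-3-oxocyclopentyl}acetaldehyde | O=CC[C@@]1(C)CCC(=O)[C@@H]1[C@@H](O[Si](CC)(CC)CC)/C=C(/C)I
F5 | step 6 | alkenylchromium dichloride from F4 (CrCl2 in place of iodine) | O=CC[C@@]1(C)CCC(=O)[C@@H]1[C@@H](O[Si](CC)(CC)CC)/C=C(/C)[Cr](Cl)Cl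
F6 | step 6 | (1R,5S,6S,9S)-9-hydroxy-6-(triethylsilyloxy)-14-nor-dauc-7-en-4-one type hydroxy ketone (C4 ketone, no isopropyl group) | O[C@H]1C[C@@]2(C)CCC(=O)[C@@H]2[C@@H](O[Si](CC)(CC)CC)C=C1C
F7 | step 6 | (1R,4S,5S,6S,9S)-4-(prop-1-en-2-yl) analogue of 17 (isopropenyl in place of isopropyl on C4) | O[C@H]1C[C@@]2(C)CC[C@@](O)(C(C)=C)[C@@H]2[C@@H](O[Si](CC)(CC)CC)C=C1C
F8 | step 8 | (1R,4R,5S,6S,9R)-6-(triethylsilyloxy)dauc-7-ene-4,9-diol | O[C@@H]1C[C@@]2(C)CC[C@@](O)(C(C)C)[C@@H]2[C@@H](O[Si](CC)(CC)CC)C=C1C
F9 | step 8 | (1R,4R,5S,6S)-4-hydroxy-6-(triethylsilyloxy)dauc-7-en-9-one | O=C1C[C@@]2(C)CC[C@@](O)(C(C)C)[C@@H]2[C@@H](O[Si](CC)(CC)CC)C=C1C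
F10 | step 10 | (1R,4R,5S,6S,9S)-dauc-7-ene-4,6,9-triol | O[C@H]1C[C@@]2(C)CC[C@@](O)(C(C)C)[C@@H]2[C@@H](O)C=C1C
A1 | alternative 1 | trans-hydrindene with C7=C9 alkene, C4 triethylsilyl ether and C6 tert-butyldimethylsilyl ether | C1=C[C@H](O[Si](C)(C)C(C)(C)C)[C@H]2[C@](O[Si](CC)(CC)CC)(C(C)C)CC[C@]2(C)C1
A2 | alternative 1 | gem-dibromocyclopropane from A1 (CBr2 bridge across C7 and C9, drawn on the face opposite the C1 methyl) | BrC1(Br)[C@H]2C[C@@]3(C)CC[C@@](O[Si](CC)(CC)CC)(C(C)C)[C@@H]3[C@@H](O[Si](C)(C)C(C)(C)C)[C@@H]12
A3 | alternative 1 | 9-acetoxy-8-bromodauc-7-ene 4-triethylsilyl 6-tert-butyldimethylsilyl bis-ether | CC(=O)O[C@H]1C[C@@]2(C)CC[C@@](O[Si](CC)(CC)CC)(C(C)C)[C@@H]2[C@@H](O[Si](C)(C)C(C)(C)C)C=C1Br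
A4 | alternative 2 | L-valine | CC(C)[C@H](N)C(=O)O
A5 | alternative 2 | methyl (3R,6R)-6-(tert-butyldimethylsilyloxy)-2-diazo-3-(2,2-dimethoxyethyl)-3,7-dimethyloctanoate | COC(=O)C(=[N+]=[N-])[C@@](C)(CC(OC)OC)CC[C@@H](O[Si](C)(C)C(C)(C)C)C(C)C
A6 | alternative 2 | methyl 2-(tert-butyldimethylsilyloxy)-5-(2,2-dimethoxyethyl)-5-methyl-2-(propan-2-yl)cyclopentane-1-carboxylate (configuration as in the SMILES) | COC(=O)[C@@H]1[C@@](C)(CC(OC)OC)CC[C@@]1(O[Si](C)(C)C(C)(C)C)C(C)C
A7 | alternative 3 | cyclopentane with C5 aldehyde, C4 triethylsilyl ether and the C1 chain CH2–CH(OAc)–C(CH3)=CHI (Z) | CC(=O)O[C@H](/C(C)=C\I)C[C@@]1(C)CC[C@@](O[Si](CC)(CC)CC)(C(C)C)[C@@H]1C=O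
A8 | alternative 3 | 9-acetoxydauc-7-en-6-ol 4-triethylsilyl ether | CC(=O)O[C@H]1C[C@@]2(C)CC[C@@](O[Si](CC)(CC)CC)(C(C)C)[C@@H]2[C@@H](O)C=C1C
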